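The runs were computed for an exercise, noise included.

The unit here is the charge of E: every entry below is a fraction of it, and you close the books when the entries add up to one.

| setting | blue | grey | birch | alder | oak |
|---|---|---|---|---|---|
| E | 0.050 M | 0.050 M | 0.050 M | 0.050 M | 0.050 M |
| D | 0.40 equiv | 1.8 equiv | 2.50 equiv | 0.800 equiv | 0.500 equiv |
| remark | run made earlier | run made earlier |  |  |  |
| time |  |  | 2.5 min | 2.5 min | 2.5 min |

| run | time / s | L / % |
|---|---|---|
| blue | 10.0 | 0.4 |
| blue | 15.0 | 0 |
| blue | 20.0 | 0.9 |
| blue | 30.0 | 0 |
| blue | 50.0 | 1.3 |
| blue | 80.0 | 1.5 |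
| grey | 10.0 | 0.6 |
| grey | 12.0 | 0.3 |
| grey | 20.0 | 2.7 |
| grey | 30.0 | 4.5 |
| grey | 50.0 | 6.0 |
| grey | 60.0 | 8.7 |
| grey | 80.0 | 9.0 |

(readings scatter by 1 percentage point)

1. which of these holds the largest part of the E at the end of birch (G / E / L)
2. which of these holds the largest part of the E at the end of alder (G / E / L)
3. which of these holds the largest part of the E at the end of oak (G / E / L)
4. L at the end of birch, in percent of the E charged



In birch, with 2.50 equiv of D, E is the limiting reagent, and I treat its passage to L as pseudo-first-order in the charged D, so that you can count half-lives. You read the clock from the last grey reading, whose 9.0% stands clear of the scatter of 1 percentage point, while blue's 1.5% barely does. Then you scale the half-life inversely with the equivalents of D: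

grey: 9.0% of L at 80.0 s means a half-life to L of 9.80 min

birch: scaled from 1.8 equiv to 2.50 equiv of D, that becomes 7.06 min

L-count, the half-lives to L elapsed at the end of a flask: 0.354 in 2.5 min

Now the ledger for birch, as I reckon it:

L: 21.8%

open balance, in forms the earlier runs do not read: 78.2%

The readings do not split that balance, so in birch I commit to the L entry and no more, and in alder to nothing. In oak, 0.500 equiv of D is the limiting charge and can carry off at most that much of E, so E is my answer there.

The forecast, which opens with “The likely scheme is stepwise”, says G for birch, G for alder, E for oak and 30% of L in birch, which is higher than my 21.8%.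

The flask gives L as the largest of the three in birch, E in alder and E in oak, with 16.8% of L in birch.

    E + D ⇌ Z + G (K = 1.70, k = 0.370 M⁻¹ s⁻¹)
    G + D ⇌ Z + L (K = 35.0, k = 0.120 M⁻¹ s⁻¹)
    G → X (k = 0.0480 s⁻¹)

The open balance of birch is X at 78.6%, beside 2.96% of E and 1.58% of G, and that closes the books. The L-count of 0.354 gave 21.8% against 16.8%. On the neighbour with 0.620 equiv of D it gives 0.0878 half-lives and 5.90% of L, and that flask holds 1.67%, with 45.1% in X. Birch has not come to rest at 2.5 min: at ten times the time, 25.0 min, the count stands at 3.54 half-lives, yet L has dropped to 13.9%, E to 0.0241% and G to 0.0485%, while X has climbed to 86.0% and D stands at 54.5% of its charge.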